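## The problem

The target is a daucane sesquiterpenoid ester. A cyclopentanone (C1–C5) is trans-fused through the C1–C5 bond to a cycloheptene (C1, C5–C10). The numbering used here is: C1 the methyl-bearing quaternary carbon, C2 the ketone, C3 a CH2, C4 the isopropyl carbinol, C5 the ring-fusion CH, C6 the ester carbinol, C8=C9 the methyl-bearing olefin, C11 the isopropyl methine, C15 the methyl on C1; β is the face of C15. Four contiguous stereocentres must be set: C1 (R), C4 (R, hydroxyl β), C5 (S, hydrogen α) and C6 (S, oxygen α). C1 is quaternary and cannot be corrected later, so it has to come first. It then differentiates the two faces of the five-membered ring, and the β-hydroxyl at C4, once in place, can send reagents at C5 and C6 to the α face. The C2 ketone and the C4 hydroxyl form a tertiary aldol that can dehydrate or cleave in strong acid or base, the C8=C9 olefin is exposed to every electrophile and oxidant, and the anisate combines a cleavable ester with an electron-rich arene. The hardest single function is the C2 carbonyl, an isolated oxidised methylene next to the quaternary C1 with no neighbouring group through which it could be introduced. A short entry is possible because the fifteen skeletal carbons are an unbroken head-to-tail farnesyl chain closed by only two bonds, C1–C10 and C4–C5, with the C8=C9 olefin and the C1 methyl exactly where a farnesyl cation cascade leaves them.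

## Retrosynthesis

**17 to 15 and 16.** The acyl–oxygen bond of the C6 ester is cut last. The anisate arene would not survive the oxidant needed for C2, and the ester is the group most at risk in the reductive unmasking, so it is kept out until the end. The precursor 15 has a single secondary hydroxyl, so the forward step only has to acylate C6 with retention under conditions that leave the aldol unit alone; 16 is commercial.

**15 to 13 (through 14).** No skeletal bond is cut. The C8=C9 olefin is traced back to a vicinal dibromide and the C6 hydroxyl to a trichloroethyl carbonate. Both masks were chosen because a single zinc reduction removes them together. They are needed because neither an olefin nor a free secondary alcohol can be present while C2 is oxidised.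

**13 to 11 (through 12).** The C2 carbonyl is traced back to the C2 methylene. The cyclase product carries no function at C2 or C3, so every enolate- or olefin-based way of reaching C2 would need a long transposition. A direct C–H oxidation is therefore placed on 11, the one intermediate in which every other CH2 or CH sits on or next to a carbon bearing oxygen or bromine. The forward reaction must be site-selective for the one electronically unbiased methylene.

**11 to 10.** The carbonate C–O bond is cut. Compound 10 is the diol with the final configuration at all four stereocentres; the forward step only has to distinguish the secondary from the tertiary hydroxyl.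

**10 to 8 (through 9).** The C5–H and C6–O bonds are cut together, leading back to the C5=C6 olefin of 8. A syn addition from the α face sets both centres at once and gives the C6 oxygen in its final configuration. The neighbouring option, hydroxyl-directed epoxidation and reductive opening, would place the C6 oxygen on the β face and need an inversion. The forward reaction must attack the face opposite to the C4 oxygen and the C1 methyl.

**8 to 7.** The two C–Br bonds are cut. The dibromide masks C8=C9, which would otherwise be the faster olefin in the hydroboration, and it serves a second time during the C2 oxidation. The forward reaction must select the unhindered C8=C9 over the C5=C6 olefin, which is flanked by two fully substituted carbons.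

**7 to 4 (through 5 and 6).** The C4–O bond is cut and the olefin is moved back from C5=C6 to C4=C5. The C4 oxygen has to sit on the β face, the face of the C1 methyl. A direct oxygen transfer (epoxidation, ene reaction) would come from the open α face, so the forward reaction must be an anti addition: an electrophile on the α face and the oxygen nucleophile from the β face at C4. The electrophile must then leave towards C6, the only neighbour of C5 that carries hydrogen. Precursor 4 is a hydrocarbon with a single stereocentre.

**4 to 3.** The C1–C10 and C4–C5 bonds are cut, which opens both rings and removes the only stereocentre. This is the cut that pays: 3 is an achiral, acyclic C15 diphosphate, and no stepwise laboratory sequence builds the quaternary C1, the seven- and five-membered rings and the C8=C9 olefin as directly. The forward reaction is asked for complete control of folding, of the absolute configuration at C1 and of the site of the final proton loss, which only a terpene cyclase provides.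

**3 to 2 to 1.** The C–O–P bond is cut to the allylic chloride 2 and then to commercial 1. The forward steps must keep the 2E,6E geometry and avoid allylic transposition.

## Roads not taken

**Alternative 1:** The cut is C1–C10 and C5–C6. In the forward direction a base-generated oxidopyrylium ylide A3 adds across the C1=C5 bond of cyclopentenone A2 in a (5+2) cycloaddition to give the oxygen-bridged tricycle A1.
- Merits: the route is convergent. One step forms two C–C bonds, the seven-membered ring, the quaternary C1 and C5. A1 already carries the C2 oxygen (silyl ether), a C4 ketone for isopropyl addition, the C8 methyl and, through the ether bridge, the C6 oxygen.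
- Weak points: the dipolarophile is β,β-disubstituted, so bond formation at the fully substituted C1 is slow and the facial, endo/exo and regiochemical outcome rests on one silyloxy stereocentre. The suprafacial addition gives the cis ring fusion (H-5 syn to the C1 methyl), which must be inverted. The seven-membered ring arrives with a C9 ketone, a C7=C8 olefin and a C6–O–C10 bridge, so the C10–O bond has to be cleaved, the C9 carbonyl deleted and the olefin moved to C8=C9.
- Comparison: Alternative 1 is better than the chosen plan at C2 and C6, where it needs neither C–H oxidation nor olefin masking. The chosen plan sets against this that the C8=C9 olefin, the isopropyl group and the correct oxidation level of the seven-membered ring come out of one step, with no redox correction afterwards.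

**Alternative 2:** The cut is C6–C7 and C7–C8, a one-carbon ring enlargement. Silyl enol ether A5, derived from the (R)-Hajos–Parrish ketone A6, is cyclopropanated with a zinc carbenoid, opened with an iron trihalide and eliminated to give cycloheptenone A4.
- Merits: C1 comes from a proline-catalysed reaction that runs on scale, C2 is oxygenated (ketal) throughout, and the ring expansion is well precedented. The enone of A4 offers the C8 carbonyl for the methyl group and C6 as an electrophilic position.
- Weak points: A4 has bare methylenes at C3 and C4, so the isopropyl carbinol must be built from the C2 carbonyl side in a long detour. The unnatural enantiomer of the catalyst is needed. The trans ring fusion is not the normal outcome of hydrogenating this enone. The C6 oxygen, the C8 methyl and the C8=C9 olefin all still have to be added.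
- Comparison: step by step this road is the most reliable of all, and it is better than the chosen plan at C1 and C2. It is clearly longer and meets its own unactivated-position problem at C4. The chosen plan delivers C4 with its isopropyl group and a usable olefin.

**Alternative 3:** The cut is C4–C5. Halogen–metal exchange of alkenyl iodide A8 (or a chromium/nickel-mediated variant) gives a C5 alkenyl metal that adds to the C4 isopropyl ketone and closes the five-membered ring to A7.
- Merits: A7 is the C2 ketal of compound 7 of the present route. The same hydroboration endgame would apply with the C2 oxygen already in place, so no C–H oxidation and no olefin masking are needed. Ring and carbinol form in one step.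
- Weak points: A8 is a cycloheptadienyl iodide with the quaternary C1 stereocentre and a keto side chain, and itself needs a multistep enantioselective synthesis. The C4 configuration depends on the facial selectivity of a ring-closing carbonyl addition guided only by C1. Enolisation of the ketone or attack by the exchange reagent can compete.
- Comparison: for the late stage this is the stronger road, and it would be preferred if the C2 oxidation of the chosen plan cannot be made selective. The chosen plan sets against it three steps from a commercial alcohol to the complete skeleton, C1 fixed by the enzyme, and C4 set by a stereospecific anti addition and not by an unguided addition to a ketone.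

Key step: step 3

Remarks on the chemistry:
- Assumption: a recombinant class 1 sesquiterpene cyclase of the carotol series whose main product is dauca-4,8-diene is available, as wild type or as a variant selected for olefin release.
- The dibromides 8–13 are the anti adducts. C8 and C9 are drawn without configuration because both centres are erased in step 9. Compound 12 is drawn without configuration at C2.
- PDP = 2,2'-[(2S,2'S)-[2,2'-bipyrrolidine]-1,1'-diylbis(methylene)]dipyridine; TrocCl = 2,2,2-trichloroethyl chloroformate.

Step 1
Reactants: 1 (2E,6E)-farnesol
Product: 2 (2E,6E)-farnesyl chloride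
Conditions: NCS, Me2S, CH2Cl2, −40 → 0 °C
Reagents that add atoms: N-chlorosuccinimide, O=C1CCC(=O)N1Cl
Why: Corey–Kim chlorination: the alkoxysulfonium salt of the primary allylic alcohol is displaced by chloride in an SN2 reaction, so neither allylic transposition nor loss of the 2E geometry is expected; no stereocentre is formed.

Step 2
Reactants: 2 (2E,6E)-farnesyl chloride
Product: 3 (2E,6E)-farnesyl diphosphate (tris-ammonium salt)
Conditions: (Bu4N)3HP2O7, MeCN, rt; then Dowex 50WX8 (NH4+ form), aq. NH4HCO3
Reagents that add atoms: tris(tetrabutylammonium) hydrogen diphosphate, CCCC[N+](CCCC)(CCCC)CCCC.CCCC[N+](CCCC)(CCCC)CCCC.CCCC[N+](CCCC)(CCCC)CCCC.OP(=O)([O-])OP(=O)([O-])[O-]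
Why: SN2 displacement of the allylic chloride by the diphosphate anion in a dipolar aprotic solvent, the standard access to prenyl diphosphates; cation exchange gives the water-soluble ammonium salt that cyclases accept.

Step 3
Reactants: 3 (2E,6E)-farnesyl diphosphate
Product: 4 (1R)-dauca-4,8-diene (daucene)
Conditions: recombinant daucene-forming class 1 sesquiterpene cyclase (carotol-synthase family), MgCl2 (10 mM), HEPES pH 7.5, DTT, 30 °C, pentane overlay
Reagents that add atoms: none
Why: The Mg2+-bound diphosphate ionises (through the tertiary allylic isomer, which allows the cisoid C8=C9 geometry) and the allyl cation is attacked at C10 by the C5=C1 olefin in a 6-exo closure that leaves the charge on C1. A 1,2-shift of C10 from C5 to C1 then forms the C1–C10 bond, enlarges the ring to the seven-membered cycloheptenyl cation and creates the quaternary C1. The C4=C11 olefin adds to the C5 cation in a 5-exo closure (C4–C5, five-membered ring), a 1,2-hydride shift moves the charge from C11 to C4, and loss of the C5 proton gives the C4=C5 olefin. The closest known reaction type is the conversion of farnesyl diphosphate into carotol and other daucanes by class 1 terpene cyclases. The only stereocentre of 4, C1, is controlled by the enzyme, whose active-site contour fixes the fold of the chain and thereby the face of C1 to which C10 migrates; no substrate stereocentre exists to do so. The step needs product specificity, that is deprotonation at C5 instead of capture of water (which gives the C5 alcohol) or proton loss elsewhere, and this is secured by the choice or engineering of the cyclase, not by the substrate.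

Step 4
Reactants: 4 (1R)-dauca-4,8-diene
Product: 7 (1R,4R)-dauca-5,8-dien-4β-ol, via hydroxy selenide 5 (not isolated), via selenoxide 6 (not isolated)
Conditions: N-(phenylseleno)phthalimide, H2O (3 equiv), CSA (cat.), CH2Cl2, 0 °C → rt; then mCPBA, CH2Cl2, −78 °C; i-Pr2NH, −78 °C → rt
Reagents that add atoms: water, O
Why: Anti hydroxyselenation followed by selenoxide syn elimination: the seleniranium ion forms on the face of C4=C5 opposite the C1 methyl and water opens it from the methyl face at C4, the carbon not shielded by the quaternary C1, which sets the 4β-hydroxyl. The C5 selenoxide has syn β-hydrogens only on C6 (C1 and C4 carry none), so elimination can give only the C5=C6 allylic alcohol. The more electron-rich tetrasubstituted olefin should react before C8=C9, and i-Pr2NH intercepts the selenenic acid before it can add to the product.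

Step 5
Reactants: 7 (1R,4R)-dauca-5,8-dien-4β-ol
Product: 8 trans-8,9-dibromodauc-5-en-4β-ol
Conditions: Br2 (1.0 equiv), pyridine (cat.), CH2Cl2, −78 °C
Reagents that add atoms: bromine, BrBr
Why: Electrophilic anti addition of bromine, the classical protection of an olefin as its vicinal dibromide: C8=C9 is an unhindered trisubstituted olefin, whereas C5=C6 is flanked by two fully substituted carbons and deactivated by the allylic hydroxyl. A transannular bromo-ether cannot form because C4 and C7 are trans on the C5=C6 bond; the two bromine-bearing centres are temporary and are erased in step 9.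

Step 6
Reactants: 8 trans-8,9-dibromodauc-5-en-4β-ol
Product: 10 trans-8,9-dibromodaucane-4β,6α-diol (5α-H), via C6 alkylborane 9 (not isolated)
Conditions: BH3·THF, THF, 0 °C → rt; then NaBO3·4H2O, THF/H2O, rt
Reagents that add atoms: sodium perborate tetrahydrate (NaBO3·4H2O), [Na+].[Na+].O[B-]1(O)OO[B-](O)(O)OO1
Why: Hydroboration–oxidation: boron adds to the less substituted C6 and hydrogen to C5 in a syn fashion from the α face, anti to the C4 oxygen (held as a borate) and to the C1 methyl, which should give the trans ring fusion (5α-H). Oxidation of the C–B bond with retention then gives the 6α-hydroxyl; the alkyl bromides are inert to borane and to the mild perborate oxidation.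

Step 7
Reactants: 10 trans-8,9-dibromodaucane-4β,6α-diol
Product: 11 trans-8,9-dibromo-4β-hydroxydaucan-6α-yl 2,2,2-trichloroethyl carbonate
Conditions: TrocCl, pyridine, DMAP (cat.), CH2Cl2, 0 °C → rt
Reagents that add atoms: 2,2,2-trichloroethyl chloroformate, ClC(=O)OCC(Cl)(Cl)Cl
Why: Chloroformate acylation of the only secondary hydroxyl; the tertiary C4 hydroxyl does not react. The electron-withdrawing carbonate protects the C6 alcohol, deactivates C6–H for step 8 and is later removed by the same zinc that unmasks the olefin.

Step 8
Reactants: 11 trans-8,9-dibromo-4β-hydroxydaucan-6α-yl 2,2,2-trichloroethyl carbonate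
Product: 13 trans-8,9-dibromo-4β-hydroxy-2-oxodaucan-6α-yl 2,2,2-trichloroethyl carbonate, via C2 alcohol 12 (not isolated)
Conditions: [Fe((S,S)-PDP)(MeCN)2](SbF6)2 (3 × 5 mol%), AcOH (3 × 0.5 equiv), 50% aq. H2O2 (3 × 1.2 equiv), MeCN, rt
Reagents that add atoms: hydrogen peroxide, OO
Why: Non-directed iron-catalysed aliphatic C–H oxidation (methylene to ketone through alcohol 12): the electrophilic iron-oxo oxidant attacks the most electron-rich accessible C–H bond. In 11 every CH2 or CH other than C2 sits on or next to a carbon bearing oxygen or bromine (C3, C5, C6, C7, C9, C10, C11), and methyl groups are not oxidised. No olefin, free secondary alcohol or electron-rich arene is present, which is why the oxidation is placed here; no stereocentre is formed.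

Step 9
Reactants: 13 trans-8,9-dibromo-4β-hydroxy-2-oxodaucan-6α-yl 2,2,2-trichloroethyl carbonate
Product: 15 (1R,4R,5S,6S)-4β,6α-dihydroxydauc-8-en-2-one, via olefinic trichloroethyl carbonate 14 (not isolated)
Conditions: Zn dust, AcOH, THF, 0 °C → rt
Reagents that add atoms: none
Why: Zinc-mediated reductive anti elimination of the vicinal dibromide regenerates C8=C9 at the position fixed by the two bromine-bearing carbons. Zinc insertion into a C–Cl bond of the trichloroethyl carbonate, β-elimination and loss of CO2 then free the C6 hydroxyl; the ketone, the tertiary alcohol and the aldol unit are stable to zinc in acetic acid.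

Step 10
Reactants: 15 (1R,4R,5S,6S)-4β,6α-dihydroxydauc-8-en-2-one; 16 4-methoxybenzoic acid
Product: 17 (1R,4R,5S,6S)-4β-hydroxy-2-oxodauc-8-en-6α-yl 4-methoxybenzoate (CNP0232277.1)
Conditions: EDC·HCl, DMAP, CH2Cl2, rt
Reagents that add atoms: none
Why: Steglich esterification: the carbodiimide-activated acid is transferred by DMAP to the single secondary hydroxyl with retention at C6, the tertiary C4 hydroxyl being too hindered to acylate. The mild, anhydrous conditions should leave the β-hydroxy ketone and the olefin intact.

Compound list

1 | (2E,6E)-farnesol | CC(C)=CCC/C(C)=C/CC/C(C)=C/CO | starting material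
2 | (2E,6E)-farnesyl chloride | CC(C)=CCC/C(C)=C/CC/C(C)=C/CCl | intermediate
3 | (2E,6E)-farnesyl diphosphate (handled as the tris-ammonium salt, free acid drawn) | CC(C)=CCC/C(C)=C/CC/C(C)=C/COP(=O)(O)OP(=O)(O)O | intermediate
4 | (1R)-dauca-4,8-diene (daucene) | C1CC(C)=CC[C@@]2(C)CCC(C(C)C)=C12 | intermediate
5 | 5α-(phenylselanyl)dauc-8-en-4β-ol (hydroxy selenide) | CC1=CC[C@@]2(C)CC[C@@](O)(C(C)C)[C@]2([Se]c3ccccc3)CC1 | intermediate (not isolated)
6 | 5α-(phenylseleninyl)dauc-8-en-4β-ol (selenoxide, configuration at selenium open) | CC1=CC[C@@]2(C)CC[C@@](O)(C(C)C)[C@]2([Se](=O)c3ccccc3)CC1 | intermediate (not isolated)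
7 | (1R,4R)-dauca-5,8-dien-4β-ol | CC1=CC[C@@]2(C)CC[C@@](O)(C(C)C)C2=CC1 | intermediate
8 | trans-8,9-dibromodauc-5-en-4β-ol | CC1(Br)C(Br)C[C@@]2(C)CC[C@@](O)(C(C)C)C2=CC1 | intermediate
9 | (trans-8,9-dibromo-4β-hydroxy-5α-daucan-6α-yl)borane (drawn as RBH2; the C4 hydroxyl is a borate ester in the flask) | B[C@H]1CC(C)(Br)C(Br)C[C@@]2(C)CC[C@@](O)(C(C)C)[C@H]12 | intermediate (not isolated)
10 | trans-8,9-dibromodaucane-4β,6α-diol (5α-H) | O[C@H]1CC(C)(Br)C(Br)C[C@@]2(C)CC[C@@](O)(C(C)C)[C@H]12 | intermediate
11 | trans-8,9-dibromo-4β-hydroxydaucan-6α-yl 2,2,2-trichloroethyl carbonate | ClC(Cl)(Cl)COC(=O)O[C@H]1CC(C)(Br)C(Br)C[C@@]2(C)CC[C@@](O)(C(C)C)[C@H]12 | intermediate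
12 | trans-8,9-dibromo-2,4β-dihydroxydaucan-6α-yl 2,2,2-trichloroethyl carbonate (C2 configuration open) | ClC(Cl)(Cl)COC(=O)O[C@H]1CC(C)(Br)C(Br)C[C@@]2(C)C(O)C[C@@](O)(C(C)C)[C@H]12 | intermediate (not isolated)
13 | trans-8,9-dibromo-4β-hydroxy-2-oxodaucan-6α-yl 2,2,2-trichloroethyl carbonate | ClC(Cl)(Cl)COC(=O)O[C@H]1CC(C)(Br)C(Br)C[C@@]2(C)C(=O)C[C@@](O)(C(C)C)[C@H]12 | intermediate
14 | 4β-hydroxy-2-oxodauc-8-en-6α-yl 2,2,2-trichloroethyl carbonate | ClC(Cl)(Cl)COC(=O)O[C@H]1CC(C)=CC[C@@]2(C)C(=O)C[C@@](O)(C(C)C)[C@H]12 | intermediate (not isolated)
15 | (1R,4R,5S,6S)-4β,6α-dihydroxydauc-8-en-2-one | O[C@H]1CC(C)=CC[C@@]2(C)C(=O)C[C@@](O)(C(C)C)[C@H]12 | intermediate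
16 | 4-methoxybenzoic acid | COc1ccc(C(=O)O)cc1 | starting material
17 | (1R,4R,5S,6S)-4β-hydroxy-2-oxodauc-8-en-6α-yl 4-methoxybenzoate | COc1ccc(C(=O)O[C@H]2CC(C)=CC[C@@]3(C)C(=O)C[C@@](O)(C(C)C)[C@H]23)cc1 | target

Total step count: 10. Longest linear sequence: 10 steps (1 to 17); 16 enters in the last step.

Steps least certain to work

**Step 8 (C2 oxidation).** The most likely failure is insufficient site discrimination or a stalled reaction: the oxidant may attack C3–H or the isopropyl methine, or fail to reach the neopentyl C2–H, because the selectivity rests only on the electronic and steric bias of the substrate. Fallback: replace substrate control by enzyme control on the unmasked ester, setting out from 10 and returning at 17.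
- 10 is esterified with 16 (EDC, DMAP) to trans-8,9-dibromo-4β-hydroxydaucan-6α-yl 4-methoxybenzoate F1.
- Zinc in acetic acid returns the olefin, giving 4β-hydroxydauc-8-en-6α-yl 4-methoxybenzoate F2.
- F2 is screened against cytochrome P450 BM3 variant libraries and terpenoid-hydroxylating fungi for hydroxylation at C2, to give 2,4β-dihydroxydauc-8-en-6α-yl 4-methoxybenzoate F3.
- Dess–Martin periodinane converts F3 into 17.
- No hydroxylase for this position of the daucane skeleton has been described, so this branch includes an enzyme screen. Allylic hydroxylation and O-demethylation are the reactions to be selected against.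

**Step 3 (key step).** The most likely failure is loss of product specificity or low turnover: capture of water by the last cation, or proton loss at another position, would compete, because olefin release at C5 depends on the fine structure of the active site.

**Step 4 (hydroxyselenation and elimination).** The most likely failure is competing selenenylation of the C8=C9 olefin or attack of water at C5, because two nucleophilic olefins are present and the seleniranium ion opens under loose, SN1-like control. Fallback, from 4 back to 7:
- NBS in aqueous acetone (0 °C) gives 5α-bromodauc-8-en-4β-ol F4.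
- K2CO3 in MeOH closes F4 to 4β,5β-epoxydauc-8-ene F5, whose oxygen now sits on the methyl face.
- Diethylaluminium 2,2,6,6-tetramethylpiperidide (Et2Al(TMP), benzene, 0 °C) isomerises F5 to 7. The base should remove a syn proton from the conformationally free C6 and not from the cyclopentane ring.

**Step 6 (hydroboration).** The most likely failure is poor facial selectivity (attack from the β face would give the cis-fused 5β-H, 6β-OH isomer) or slow addition to the very hindered olefin. Fallback, from 7 (before bromination) back to 10:
- VO(acac)2 and t-BuOOH (CH2Cl2, 0 °C) give 5β,6β-epoxydauc-8-en-4β-ol F6 by hydroxyl-directed epoxidation.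
- Cp2TiCl (from Cp2TiCl2 and Mn) with 1,4-cyclohexadiene in THF opens F6 to the C5 radical, which should take up hydrogen from the α face, away from the C1 methyl, the C4 hydroxyl and the C6 titanium alkoxide, to give dauc-8-ene-4β,6β-diol (5α-H) F7.
- Dess–Martin periodinane oxidises F7 to 4β-hydroxydauc-8-en-6-one F8.
- Me4NBH(OAc)3 (MeCN/AcOH, −20 °C) delivers hydride from the face of the C4 hydroxyl to give dauc-8-ene-4β,6α-diol F9.
- Bromine at −78 °C converts F9 into 10.

Further compounds

F1 | step 8 | trans-8,9-dibromo-4β-hydroxydaucan-6α-yl 4-methoxybenzoate | COc1ccc(C(=O)O[C@H]2CC(C)(Br)C(Br)C[C@@]3(C)CC[C@@](O)(C(C)C)[C@H]23)cc1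
F2 | step 8 | 4β-hydroxydauc-8-en-6α-yl 4-methoxybenzoate | COc1ccc(C(=O)O[C@H]2CC(C)=CC[C@@]3(C)CC[C@@](O)(C(C)C)[C@H]23)cc1
F3 | step 8 | 2,4β-dihydroxydauc-8-en-6α-yl 4-methoxybenzoate (C2 configuration open) | COc1ccc(C(=O)O[C@H]2CC(C)=CC[C@@]3(C)C(O)C[C@@](O)(C(C)C)[C@H]23)cc1
F4 | step 4 | 5α-bromodauc-8-en-4β-ol | CC1=CC[C@@]2(C)CC[C@@](O)(C(C)C)[C@]2(Br)CC1
F5 | step 4 | 4β,5β-epoxydauc-8-ene | CC1=CC[C@@]2(C)CC[C@]3(C(C)C)O[C@]23CC1
F6 | step 6 | 5β,6β-epoxydauc-8-en-4β-ol | CC1=CC[C@@]2(C)CC[C@@](O)(C(C)C)[C@]23O[C@@H]3C1
F7 | step 6 | dauc-8-ene-4β,6β-diol (5α-H) | O[C@@H]1CC(C)=CC[C@@]2(C)CC[C@@](O)(C(C)C)[C@H]12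
F8 | step 6 | 4β-hydroxydauc-8-en-6-one (5α-H) | O=C1CC(C)=CC[C@@]2(C)CC[C@@](O)(C(C)C)[C@H]12
F9 | step 6 | dauc-8-ene-4β,6α-diol (5α-H) | O[C@H]1CC(C)=CC[C@@]2(C)CC[C@@](O)(C(C)C)[C@H]12
A1 | alternative 1 | endo (5+2) adduct, 8-oxabicyclo[3.2.1]octenone fused to the cyclopentanone (C9 and C4 ketones, C2 silyl ether) | [C@@H]12O[C@@H](C(=O)C(C)=C1)[C@@]3(C)[C@H](O[Si](C)(C)C(C)(C)C)CC(=O)[C@@H]23
A2 | alternative 1 | 4-(tert-butyldimethylsilyloxy)-3-methylcyclopent-2-en-1-one (enantiomer leading to A1) | CC1=CC(=O)C[C@H]1O[Si](C)(C)C(C)(C)C
A3 | alternative 1 | 4-methyl-3-oxidopyrylium ylide | Cc1cc[o+]cc1[O-]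
A4 | alternative 2 | trans-fused bicyclo[5.3.0]dec-6-en-8-one with C2 ketal | C1=CC(=O)CC[C@@]2(C)C3(OCCO3)CC[C@H]12
A5 | alternative 2 | trimethylsilyl enol ether of the trans-hydrindanone with C2 ketal | C1=C(O[Si](C)(C)C)CC[C@@]2(C)C3(OCCO3)CC[C@H]12
A6 | alternative 2 | (R)-Hajos–Parrish ketone | O=C1C=C2CCC(=O)[C@]2(C)CC1
A7 | alternative 3 | bicyclic tertiary allylic alcohol with C5=C6 and C8=C9 olefins and C2 ketal | C1C(C)=CC[C@@]2(C)C3(OCCO3)C[C@@](O)(C(C)C)C2=C1
A8 | alternative 3 | cycloheptadienyl iodide with C2 ketal and C4 isopropyl ketone side chain | C1C(C)=CC[C@@](C)(C3(OCCO3)CC(=O)C(C)C)C(I)=C1
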